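**Retrosynthetic overview**

1. The target is reached by hydrogenolysis of its hepta-O-benzyl ether. In the lower unit, C3–OH and C4–H2 come from hydroboration of a C3=C4 alkene, and the C2–aryl bond from enantioselective aryl transfer to a benzopyrylium ion; both go back to a coumarin.
2. The upper C ring comes from a hetero-Diels–Alder reaction of an o-quinone methide with 3,4-bis(benzyloxy)styrene (upper C2/C4 cis). The methide carbon (upper C4) is the formyl carbon on lower C8.
3. The lower C ring is first closed flat, as an α-pyranone: the C3–C4 bond is made by an intramolecular Wittig reaction after O-acylation of the single phenol of a 2-hydroxybenzene-1,3-dicarbaldehyde with Ph3P=C=C=O.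
4. Enabling feature: in the lower A ring, O1 (on C8a) lies between C4a, which carries C4, and C8, which carries C4 of the upper unit. Both ortho carbons bear a one-carbon branch, so the ring maps onto a mirror-symmetric dialdehyde with one phenol; either formyl group gives the same coumarin and the other remains as the 4→8 anchor.
5. Ring order: lower pyranone ring (step 2), then upper pyran ring (step 5), then the lower ring is made stereogenic (steps 6 to 8).

Key step: step 2

Assumption: 1 is taken as a catalogue compound (otherwise one Vilsmeier–Haack step from phloroglucinol), and in steps 5 and 7 the catalyst antipode is the one that gives the configuration drawn.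

**Route**

Step 1
Reactants: 1 2,4,6-trihydroxybenzene-1,3-dicarbaldehyde
Product: 2 4,6-bis(benzyloxy)-2-hydroxybenzene-1,3-dicarbaldehyde
Conditions: BnBr (2.05 equiv), K2CO3 (2.1 equiv), DMF, 0 °C to rt
Reagents that add atoms: benzyl bromide, BrCc1ccccc1
Why: Williamson ether synthesis in which the 4- and 6-OH groups (each para to one formyl group) should be alkylated while the 2-OH, wedged between and chelated by two formyl groups, stays free, as in the selective dibenzylation of 2,4,6-trihydroxybenzaldehyde.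

Step 2
Reactants: 2 4,6-bis(benzyloxy)-2-hydroxybenzene-1,3-dicarbaldehyde; 3 ketenylidene(triphenyl)phosphorane
Product: 5 5,7-bis(benzyloxy)-2-oxo-2H-chromene-8-carbaldehyde, via acyl ylide 4 (not isolated)
Conditions: 3 (1.1 equiv, slow addition), toluene, 110 °C
Reagents that add atoms: none
Why: The acidic phenol O–H adds across the cumulated C=C of 3 (O-acylation) to give the ester-stabilised ylide 4, whose ylide carbon (future C3) attacks the neighbouring formyl carbon (future C4) and, through the oxaphosphetane, expels Ph3PO to form the C3=C4 bond; the closest known reaction type is the coumarin synthesis from salicylaldehydes and ketenylidenephosphoranes (intramolecular Wittig reaction). The pyranone ring is closed by the C3–C4 bond in a 6-exo-trig addition of the ylide to the C=O, followed by cycloreversion. No stereocentre is formed: the ring is made flat on purpose and becomes the stereogenic C ring in steps 6 to 8. The selectivity needed is a single annulation at a defined formyl group; the mirror plane of 2 makes the two formyl groups equivalent, and the only phenol is used up and masked as the lactone, so the second formyl group cannot cyclise and stays as the C8 handle, which fixes the 4→8 linkage without C6/C8 competition. Intermolecular olefination of that formyl group by 4 should be outrun by the six-ring closure, helped by slow addition of 3.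

Step 3
Reactants: 5 5,7-bis(benzyloxy)-2-oxo-2H-chromene-8-carbaldehyde; 6 3-(benzyloxy)phenol
Product: 8 5,7-bis(benzyloxy)-8-{[4-(benzyloxy)-2-hydroxyphenyl](hydroxy)methyl}-2H-chromen-2-one (racemic), via magnesium phenolate 7 (not isolated)
Conditions: 6, EtMgBr (1.0 equiv), Et2O, 0 °C; then toluene, 5, rt; cold aq NH4Cl
Reagents that add atoms: none
Why: Ortho-specific hydroxyalkylation of a magnesium phenolate (Friedel–Crafts type), in which the Mg-bound aldehyde is delivered through a six-membered chelate to the ortho carbon para to OBn; the carbinol centre forms as a racemate and is erased in step 5.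

Step 4
Reactants: 9 3,4-bis(benzyloxy)benzaldehyde
Product: 10 1,2-bis(benzyloxy)-4-ethenylbenzene
Conditions: Ph3PCH3Br, KOtBu, THF, 0 °C to rt
Reagents that add atoms: methyltriphenylphosphonium bromide, C[P+](c1ccccc1)(c1ccccc1)c1ccccc1.[Br-]
Why: Wittig methylenation of an aromatic aldehyde.

Step 5
Reactants: 8 5,7-bis(benzyloxy)-8-{[4-(benzyloxy)-2-hydroxyphenyl](hydroxy)methyl}-2H-chromen-2-one; 10 1,2-bis(benzyloxy)-4-ethenylbenzene
Product: 12 5,7-bis(benzyloxy)-8-{(2S,4S)-7-(benzyloxy)-2-[3,4-bis(benzyloxy)phenyl]-3,4-dihydro-2H-chromen-4-yl}-2H-chromen-2-one, via o-quinone methide 11 (not isolated)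
Conditions: chiral BINOL-derived N-triflylphosphoramide (5 mol%), 10 (2 equiv), CH2Cl2, −20 °C to rt
Reagents that add atoms: none
Why: Brønsted-acid-catalysed dehydration gives o-quinone methide 11 hydrogen-bonded to the chiral phosphoramide, and its inverse-electron-demand hetero-Diels–Alder reaction with the electron-rich styrene (CH2 terminus to the methide carbon, benzylic carbon to oxygen) through the endo transition state should give the 2,4-cis chroman, with the catalyst choosing the (2S,4S) face and the lactone-masked lower oxygen unable to compete for ring closure.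

Step 6
Reactants: 12 5,7-bis(benzyloxy)-8-{(2S,4S)-7-(benzyloxy)-2-[3,4-bis(benzyloxy)phenyl]-3,4-dihydro-2H-chromen-4-yl}-2H-chromen-2-one
Product: 14 (2S,4S)-7-(benzyloxy)-4-[5,7-bis(benzyloxy)-2-ethoxy-2H-chromen-8-yl]-2-[3,4-bis(benzyloxy)phenyl]-3,4-dihydro-2H-chromene (acetal epimers), via lactol 13 (not isolated)
Conditions: i-Bu2AlH (1.2 equiv), CH2Cl2, −78 °C; then EtOH, pyridinium p-toluenesulfonate (cat.), rt
Reagents that add atoms: ethanol, CCO
Why: Half-reduction of the lactone to the lactol followed by acid-catalysed acetalisation through the donor-stabilised benzopyrylium ion; the acetal configuration is irrelevant because it is lost on ionisation in step 7.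

Step 7
Reactants: 14 (2S,4S)-7-(benzyloxy)-4-[5,7-bis(benzyloxy)-2-ethoxy-2H-chromen-8-yl]-2-[3,4-bis(benzyloxy)phenyl]-3,4-dihydro-2H-chromene; 15 [3,4-bis(benzyloxy)phenyl]boronic acid
Product: 17 (2S,4S)-7-(benzyloxy)-4-{(2S)-5,7-bis(benzyloxy)-2-[3,4-bis(benzyloxy)phenyl]-2H-chromen-8-yl}-2-[3,4-bis(benzyloxy)phenyl]-3,4-dihydro-2H-chromene, via diethyl boronate 16 (not isolated)
Conditions: 15, EtOH, 4 Å MS, EtOAc, rt; then 14, Yb(OTf)3 (5 mol%), chiral tartaric-acid-derived dihydroxy monoamide acid (10 mol%), EtOAc, −20 °C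
Reagents that add atoms: none
Why: Enantioselective boronate addition to a chromene acetal, in which Yb(OTf)3 ionises the acetal to the aromatic benzopyrylium ion and the boronate, exchanged onto the chiral dihydroxy acid, transfers its aryl group as an ate complex to one face of C2 (catalyst control, 2S); any C2 epimer is a diastereomer and can be removed.

Step 8
Reactants: 17 (2S,4S)-7-(benzyloxy)-4-{(2S)-5,7-bis(benzyloxy)-2-[3,4-bis(benzyloxy)phenyl]-2H-chromen-8-yl}-2-[3,4-bis(benzyloxy)phenyl]-3,4-dihydro-2H-chromene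
Product: 18 (2R,3S)-5,7-bis(benzyloxy)-8-{(2S,4S)-7-(benzyloxy)-2-[3,4-bis(benzyloxy)phenyl]-3,4-dihydro-2H-chromen-4-yl}-2-[3,4-bis(benzyloxy)phenyl]-3,4-dihydro-2H-chromen-3-ol
Conditions: BH3·THF, THF, 0 °C to rt; then aq NaOH, H2O2, 0 °C
Reagents that add atoms: hydrogen peroxide, OO
Why: Hydroboration–oxidation in which boron adds to C3 (hydrogen to the benzylic C4) on the face anti to the C2 aryl group and is replaced by OH with retention, which should give the 2,3-trans (2R,3S) alcohol.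

Step 9
Reactants: 18 (2R,3S)-5,7-bis(benzyloxy)-8-{(2S,4S)-7-(benzyloxy)-2-[3,4-bis(benzyloxy)phenyl]-3,4-dihydro-2H-chromen-4-yl}-2-[3,4-bis(benzyloxy)phenyl]-3,4-dihydro-2H-chromen-3-ol
Product: 19 (2R,3S)-8-[(2S,4S)-2-(3,4-dihydroxyphenyl)-7-hydroxy-3,4-dihydro-2H-chromen-4-yl]-2-(3,4-dihydroxyphenyl)-3,4-dihydro-2H-chromene-3,5,7-triol
Conditions: H2 (1 atm), Pd(OH)2/C, THF/MeOH, rt
Reagents that add atoms: none
Why: Hydrogenolysis of the seven benzyl ethers under neutral conditions, which should leave the ring C2–O ethers and all four stereocentres untouched.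

**Compound list**

1 | 2,4,6-trihydroxybenzene-1,3-dicarbaldehyde | O=Cc1c(O)cc(O)c(C=O)c1O | starting material
2 | 4,6-bis(benzyloxy)-2-hydroxybenzene-1,3-dicarbaldehyde | O=Cc1c(OCc2ccccc2)cc(OCc2ccccc2)c(C=O)c1O | intermediate
3 | ketenylidene(triphenyl)phosphorane | O=C=C=P(c1ccccc1)(c1ccccc1)c1ccccc1 | starting material
4 | 3,5-bis(benzyloxy)-2,6-diformylphenyl (triphenylphosphoranylidene)acetate | O=Cc1c(OCc2ccccc2)cc(OCc2ccccc2)c(C=O)c1OC(=O)C=P(c1ccccc1)(c1ccccc1)c1ccccc1 | intermediate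
5 | 5,7-bis(benzyloxy)-2-oxo-2H-chromene-8-carbaldehyde | O=Cc1c(OCc2ccccc2)cc(OCc2ccccc2)c2C=CC(=O)Oc12 | intermediate
6 | 3-(benzyloxy)phenol | Oc1cccc(OCc2ccccc2)c1 | starting material
7 | bromomagnesium 3-(benzyloxy)phenolate | Br[Mg]Oc1cccc(OCc2ccccc2)c1 | intermediate
8 | 5,7-bis(benzyloxy)-8-{[4-(benzyloxy)-2-hydroxyphenyl](hydroxy)methyl}-2H-chromen-2-one (racemic) | OC(c1ccc(OCc2ccccc2)cc1O)c1c(OCc2ccccc2)cc(OCc2ccccc2)c2C=CC(=O)Oc12 | intermediate
9 | 3,4-bis(benzyloxy)benzaldehyde | O=Cc1ccc(OCc2ccccc2)c(OCc2ccccc2)c1 | starting material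
10 | 1,2-bis(benzyloxy)-4-ethenylbenzene | C=Cc1ccc(OCc2ccccc2)c(OCc2ccccc2)c1 | intermediate
11 | 3-(benzyloxy)-6-{[5,7-bis(benzyloxy)-2-oxo-2H-chromen-8-yl]methylidene}cyclohexa-2,4-dien-1-one | O=C1C=C(OCc2ccccc2)C=CC1=Cc1c(OCc2ccccc2)cc(OCc2ccccc2)c2C=CC(=O)Oc12 | intermediate
12 | 5,7-bis(benzyloxy)-8-{(2S,4S)-7-(benzyloxy)-2-[3,4-bis(benzyloxy)phenyl]-3,4-dihydro-2H-chromen-4-yl}-2H-chromen-2-one | C(c1ccccc1)Oc1ccc2c(c1)O[C@H](c1ccc(OCc3ccccc3)c(OCc3ccccc3)c1)C[C@@H]2c1c(OCc2ccccc2)cc(OCc2ccccc2)c2c1OC(=O)C=C2 | intermediate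
13 | 5,7-bis(benzyloxy)-8-{(2S,4S)-7-(benzyloxy)-2-[3,4-bis(benzyloxy)phenyl]-3,4-dihydro-2H-chromen-4-yl}-2H-chromen-2-ol | C(c1ccccc1)Oc1ccc2c(c1)O[C@H](c1ccc(OCc3ccccc3)c(OCc3ccccc3)c1)C[C@@H]2c1c(OCc2ccccc2)cc(OCc2ccccc2)c2c1OC(O)C=C2 | intermediate
14 | (2S,4S)-7-(benzyloxy)-4-[5,7-bis(benzyloxy)-2-ethoxy-2H-chromen-8-yl]-2-[3,4-bis(benzyloxy)phenyl]-3,4-dihydro-2H-chromene | C(c1ccccc1)Oc1ccc2c(c1)O[C@H](c1ccc(OCc3ccccc3)c(OCc3ccccc3)c1)C[C@@H]2c1c(OCc2ccccc2)cc(OCc2ccccc2)c2c1OC(OCC)C=C2 | intermediate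
15 | [3,4-bis(benzyloxy)phenyl]boronic acid | OB(O)c1ccc(OCc2ccccc2)c(OCc2ccccc2)c1 | starting material
16 | diethyl [3,4-bis(benzyloxy)phenyl]boronate | CCOB(OCC)c1ccc(OCc2ccccc2)c(OCc2ccccc2)c1 | intermediate
17 | (2S,4S)-7-(benzyloxy)-4-{(2S)-5,7-bis(benzyloxy)-2-[3,4-bis(benzyloxy)phenyl]-2H-chromen-8-yl}-2-[3,4-bis(benzyloxy)phenyl]-3,4-dihydro-2H-chromene | C(c1ccccc1)Oc1ccc2c(c1)O[C@H](c1ccc(OCc3ccccc3)c(OCc3ccccc3)c1)C[C@@H]2c1c(OCc2ccccc2)cc(OCc2ccccc2)c2c1O[C@H](c1ccc(OCc3ccccc3)c(OCc3ccccc3)c1)C=C2 | intermediate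
18 | (2R,3S)-5,7-bis(benzyloxy)-8-{(2S,4S)-7-(benzyloxy)-2-[3,4-bis(benzyloxy)phenyl]-3,4-dihydro-2H-chromen-4-yl}-2-[3,4-bis(benzyloxy)phenyl]-3,4-dihydro-2H-chromen-3-ol | C(c1ccccc1)Oc1ccc2c(c1)O[C@H](c1ccc(OCc3ccccc3)c(OCc3ccccc3)c1)C[C@@H]2c1c(OCc2ccccc2)cc(OCc2ccccc2)c2c1O[C@H](c1ccc(OCc3ccccc3)c(OCc3ccccc3)c1)[C@@H](O)C2 | intermediate
19 | (2R,3S)-8-[(2S,4S)-2-(3,4-dihydroxyphenyl)-7-hydroxy-3,4-dihydro-2H-chromen-4-yl]-2-(3,4-dihydroxyphenyl)-3,4-dihydro-2H-chromene-3,5,7-triol | Oc1ccc2c(c1)O[C@H](c1ccc(O)c(O)c1)C[C@@H]2c1c(O)cc(O)c2c1O[C@H](c1ccc(O)c(O)c1)[C@@H](O)C2 | target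

**Step count**

Total steps: 9. Longest linear sequence: 8 steps (1, 2, 3, 5, 6, 7, 8, 9); step 4 is a one-step side branch.

**Three steps most likely to fail**

Step 5. The diarylmethyl cation behind 11 is very strongly donor-stabilised, so the styrene may add stepwise with poor facial discrimination by the chiral acid, or the methide may oligomerise. The fallback sets out from 8 and builds the upper ring flat as well:
- oxidation with MnO2 (CH2Cl2) to [4-(benzyloxy)-2-hydroxyphenyl][5,7-bis(benzyloxy)-2-oxo-2H-chromen-8-yl]methanone F1;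
- a second O-acylation and intramolecular Wittig reaction with 3 (toluene, reflux) to the stereocentre-free biscoumarin 7-(benzyloxy)-4-[5,7-bis(benzyloxy)-2-oxo-2H-chromen-8-yl]-2H-chromen-2-one F2;
- twofold i-Bu2AlH reduction and ethanolysis to the bis-acetal 7-(benzyloxy)-4-[5,7-bis(benzyloxy)-2-ethoxy-2H-chromen-8-yl]-2-ethoxy-2H-chromene F3;
- twofold enantioselective aryl transfer from 15 under the conditions of step 7 to (2S)-7-(benzyloxy)-4-{(2S)-5,7-bis(benzyloxy)-2-[3,4-bis(benzyloxy)phenyl]-2H-chromen-8-yl}-2-[3,4-bis(benzyloxy)phenyl]-2H-chromene F4, in which both C2 centres have the same spatial sense and are set by one catalyst;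
- hydroboration–oxidation of the less hindered lower C3=C4 bond with 9-borabicyclo[3.3.1]nonane to (2R,3S)-5,7-bis(benzyloxy)-8-{(2S)-7-(benzyloxy)-2-[3,4-bis(benzyloxy)phenyl]-2H-chromen-4-yl}-2-[3,4-bis(benzyloxy)phenyl]-3,4-dihydro-2H-chromen-3-ol F5;
- ionic hydrogenation of the upper trisubstituted alkene (Et3SiH, CF3CO2H, CH2Cl2, −40 °C), in which axial hydride delivery to the C4 cation should give the 2,4-cis unit.

It comes back to the route at 18.

Step 7. Aryl transfer to the strongly stabilised 5,7-dialkoxybenzopyrylium ion may be slow, may compete with attack at C4, or may show low facial selectivity next to the bulky C8 substituent. The fallback sets out from 12: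
- addition of 3,4-bis(benzyloxy)phenylmagnesium bromide to the lactone carbonyl and dehydration with HBF4 to the flavylium salt 5,7-bis(benzyloxy)-8-{(2S,4S)-7-(benzyloxy)-2-[3,4-bis(benzyloxy)phenyl]-3,4-dihydro-2H-chromen-4-yl}-2-[3,4-bis(benzyloxy)phenyl]chromenylium tetrafluoroborate F6;
- hydride transfer from diethyl 2,6-dimethyl-1,4-dihydropyridine-3,5-dicarboxylate to C4, giving the 4H-chromene (2S,4S)-7-(benzyloxy)-4-{5,7-bis(benzyloxy)-2-[3,4-bis(benzyloxy)phenyl]-4H-chromen-8-yl}-2-[3,4-bis(benzyloxy)phenyl]-3,4-dihydro-2H-chromene F7;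
- asymmetric hydroboration–oxidation with monoisopinocampheylborane, where reagent control and syn addition should set lower C2 and C3 trans in one operation.

It comes back to the route at 18.

Step 3. Addition to the hindered, donor-deactivated aldehyde may be sluggish, and the carbinol may ionise further and be captured by a second phenol. The fallback sets out from 5 and 6:
- condensation with PhB(OH)2 (cat. propanoic acid, toluene, azeotropic removal of water), in which boron templates the ortho attack and caps the benzylic oxygen, to 5,7-bis(benzyloxy)-8-[7-(benzyloxy)-2-phenyl-4H-1,3,2-benzodioxaborinin-4-yl]-2H-chromen-2-one F8;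
- oxidative removal of boron (H2O2, THF, 0 °C).

It comes back to the route at 8.

Further compounds
F1 | step 5 | [4-(benzyloxy)-2-hydroxyphenyl][5,7-bis(benzyloxy)-2-oxo-2H-chromen-8-yl]methanone | O=C(c1ccc(OCc2ccccc2)cc1O)c1c(OCc2ccccc2)cc(OCc2ccccc2)c2C=CC(=O)Oc12
F2 | step 5 | 7-(benzyloxy)-4-[5,7-bis(benzyloxy)-2-oxo-2H-chromen-8-yl]-2H-chromen-2-one | O=C1C=C(c2c(OCc3ccccc3)cc(OCc3ccccc3)c3C=CC(=O)Oc23)c2ccc(OCc3ccccc3)cc2O1
F3 | step 5 | 7-(benzyloxy)-4-[5,7-bis(benzyloxy)-2-ethoxy-2H-chromen-8-yl]-2-ethoxy-2H-chromene | CCOC1C=C(c2c(OCc3ccccc3)cc(OCc3ccccc3)c3C=CC(OCC)Oc23)c2ccc(OCc3ccccc3)cc2O1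
F4 | step 5 | (2S)-7-(benzyloxy)-4-{(2S)-5,7-bis(benzyloxy)-2-[3,4-bis(benzyloxy)phenyl]-2H-chromen-8-yl}-2-[3,4-bis(benzyloxy)phenyl]-2H-chromene | C(c1ccccc1)Oc1ccc2c(c1)O[C@H](c1ccc(OCc3ccccc3)c(OCc3ccccc3)c1)C=C2c1c(OCc2ccccc2)cc(OCc2ccccc2)c2c1O[C@H](c1ccc(OCc3ccccc3)c(OCc3ccccc3)c1)C=C2
F5 | step 5 | (2R,3S)-5,7-bis(benzyloxy)-8-{(2S)-7-(benzyloxy)-2-[3,4-bis(benzyloxy)phenyl]-2H-chromen-4-yl}-2-[3,4-bis(benzyloxy)phenyl]-3,4-dihydro-2H-chromen-3-ol | C(c1ccccc1)Oc1ccc2c(c1)O[C@H](c1ccc(OCc3ccccc3)c(OCc3ccccc3)c1)C=C2c1c(OCc2ccccc2)cc(OCc2ccccc2)c2c1O[C@H](c1ccc(OCc3ccccc3)c(OCc3ccccc3)c1)[C@@H](O)C2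
F6 | step 7 | 5,7-bis(benzyloxy)-8-{(2S,4S)-7-(benzyloxy)-2-[3,4-bis(benzyloxy)phenyl]-3,4-dihydro-2H-chromen-4-yl}-2-[3,4-bis(benzyloxy)phenyl]chromenylium tetrafluoroborate | C(c1ccccc1)Oc1ccc2c(c1)O[C@H](c1ccc(OCc3ccccc3)c(OCc3ccccc3)c1)C[C@@H]2c1c(OCc2ccccc2)cc(OCc2ccccc2)c2ccc(-c3ccc(OCc4ccccc4)c(OCc4ccccc4)c3)[o+]c12.F[B-](F)(F)F
F7 | step 7 | (2S,4S)-7-(benzyloxy)-4-{5,7-bis(benzyloxy)-2-[3,4-bis(benzyloxy)phenyl]-4H-chromen-8-yl}-2-[3,4-bis(benzyloxy)phenyl]-3,4-dihydro-2H-chromene | C(c1ccccc1)Oc1ccc2c(c1)O[C@H](c1ccc(OCc3ccccc3)c(OCc3ccccc3)c1)C[C@@H]2c1c(OCc2ccccc2)cc(OCc2ccccc2)c2c1OC(c1ccc(OCc3ccccc3)c(OCc3ccccc3)c1)=CC2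
F8 | step 3 | 5,7-bis(benzyloxy)-8-[7-(benzyloxy)-2-phenyl-4H-1,3,2-benzodioxaborinin-4-yl]-2H-chromen-2-one | B1(c2ccccc2)Oc2cc(OCc3ccccc3)ccc2C(O1)c1c(OCc2ccccc2)cc(OCc2ccccc2)c2C=CC(=O)Oc12
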